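The data stem from a simulated flask for an exercise, noise included.

Compare the charges before the clock.

in all of them: partner 0.444 M; free catalyst 0.96 mM
- elm: substrate 0.34 M; temperature 75 °C; run made earlier
- cedar: substrate 0.48 M; temperature 100 °C; run made earlier
- oak: substrate 0.52 M; temperature 75 °C; run made earlier
- Friday's: substrate 0.37 M; at 80 °C until 80 s, from then on at 120 °C; time 4.0 min
- Sunday's: substrate 0.60 M; at 120 °C throughout; time 4.0 min

| run | time / s | product / % | substrate / % |
|---|---|---|---|
| elm | 10.0 | 3 | 92 |
| elm | 20.0 | 8 | 87 |
| elm | 30.0 | 19 | 88 |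
| elm | 60.0 | 21 | 75 |
| elm | 120 | 41 | 58 |
| cedar | 10.0 | 12 | 90 |
| cedar | 12.0 | 12 | 89 |
| cedar | 20.0 | 15 | 83 |
| cedar | 40.0 | 29 | 70 |
| oak | 10.0 | 4 | 98 |
| oak | 30.0 | 10 | 91 |
| oak | 60.0 | 18 | 86 |
| oak | 80.0 | 19 | 79 |
| oak | 120 | 28 | 72 |

(each reading ± 2 percentage points)

- a reading or a percentage of product counts all its forms, free or not

* the winner by amount of product, in percent of the substrate charged; "neither" if no more than 2 percentage points parts them (Friday's / Sunday's / neither)
* how much product is there at the end, in percent of the substrate charged: Friday's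
* how much product is there at the end, in percent of the substrate charged: Sunday's

1. Charges. Assume one partner and one substrate per product. The ceiling Y is then the partner charge over the substrate charge, capped at 100 %; for Sunday's flask it is 74.0 %. Sunday's flask holds less partner than substrate, so partner is its limiting reagent. Friday's flask holds more partner than substrate: its ratio of 120 % caps at 100 %.

2. Early stretch. At 75 °C, the elm run reads 1.16 mM s⁻¹ over 120 s, and the oak run, with a larger charge, reads 1.21 mM s⁻¹. The two rates are about equal, so the rate r reads as zero order in substrate. It integrates to P = r t, with P the product concentration and t the time. The cedar run at 100 °C reads 3.48 mM s⁻¹.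

3. Middle. Take a hotter flask as no slower, and reckon with these readings. On that estimate, Friday's flask makes about 0.0929 M in its first 80 s, leaving about 0.277 M of substrate. At the cedar rate, that remainder takes 79.6 s, less than the 160 s still on the clock.

4. End. At the cedar rate, the estimated time for Sunday's flask to make product equal to its partner charge is 128 s, less than the 240 s allowed. That spare time is the margin against any slowing at low partner. The reckoning here therefore gives near 100 % for Friday's flask and Y for Sunday's flask.

The forecast, which agrees, names Friday's, with 99 % and 74 %, since Sunday's flask “runs out of partner”.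

The flask gives Friday's: 98.9 % for Friday's and 73.8 % for Sunday's.

    free catalyst + product ⇌ idle complex (K = 0.901 M⁻¹, k = 0.507 M⁻¹ s⁻¹, Ea = 73.0 kJ mol⁻¹, ΔH = −7.00 kJ mol⁻¹)
    substrate + catalyst intermediate A ⇌ catalyst intermediate B (K = 3.40 M⁻¹, k = 726 M⁻¹ s⁻¹, Ea = 52.0 kJ mol⁻¹, ΔH = −80.0 kJ mol⁻¹)
    partner ⇌ dormant form (K = 0.360, k = 0.0319 s⁻¹, Ea = 106 kJ mol⁻¹, ΔH = −25.0 kJ mol⁻¹)
    catalyst intermediate B → free catalyst + product (k = 18.3 s⁻¹, Ea = 66.0 kJ mol⁻¹)
    partner + free catalyst → catalyst intermediate A (k = 7.59 M⁻¹ s⁻¹, Ea = 51.0 kJ mol⁻¹)
    (constants at 80 °C)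

Sunday's flask ends at 73.8 % against its ceiling of 74.0 %, with partner down to 0.238 % of its charge and substrate at 26.2 % after 4.00 min. The substrate charge is the main reason for the gap to Friday's flask: with that difference removed, Sunday's flask gives 99.9 % instead of 73.8 %. The temperature programme is not the reason: with that difference removed, Sunday's flask gives 72.8 %.

For a neighbour of Sunday's flask charged with 0.11 M of partner, the ceiling is 18.3 %. The simulated neighbour gives 18.3 %.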